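**Strategy.** Everything rests on cutting the C3–C4 bond of the 7-oxabicyclo[4.1.0]heptan-2-one core (C3 carries the isovalerate, C4 the side chain). The C3 oxygen, C4 and the exocyclic C2′=C1′H2 methylene form a homoallylic-alcohol (ene) retron. One chelation-controlled intramolecular carbonyl-ene reaction of an acyclic epoxy α-keto aldehyde therefore closes the cyclohexanone ring onto the preformed oxirane and creates the C3 hydroxyl, the methylene group and the C3/C4 stereocentres together. The precursor is a farnesane-type chain with a (Z)-trisubstituted alkene, assembled from two alkynols by copper-catalysed anti-carbomagnesiation; esterification, oxidation and a singlet-oxygen ene reaction complete the synthesis.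

Key step: step 11

Remarks on the chemistry:
- Atom labels: C1–C6/O7 follow 7-oxabicyclo[4.1.0]heptan-2-one numbering; primed atoms belong to the side chain (C1′ = exocyclic CH2, C3′ = side-chain C=O or its carbinol precursor, C4′ = CH2 next to it).
- Assumption: the carbinol centre of the right-hand fragment (C4 of 5, later C3′) is carried as both epimers, because step 14 oxidises it to the ketone; its SMILES carry no descriptor.

**Step 1**
Reactants: 1 4-methylpent-3-en-1-ol
Product: 3 (3RS)-6-methylhept-5-en-1-yn-3-ol, via 4-methylpent-3-enal 2 (not isolated)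
Conditions: (COCl)2, DMSO, CH2Cl2, −78 °C; Et3N; then HC≡CMgBr (THF, excess), −78 → 0 °C; aq. NH4Cl
Reagents that add atoms: ethynylmagnesium bromide, C#C[Mg]Br
Why: Swern oxidation followed in the same flask by Grignard addition traps the isomerisation-prone β,γ-unsaturated aldehyde as soon as it forms; the carbinol centre is formed without control, which is acceptable because it is oxidised later.

**Step 2**
Reactants: 3 (3RS)-6-methylhept-5-en-1-yn-3-ol
Product: 5 (2Z,4RS)-3,7-dimethylocta-2,6-diene-1,4-diol, via alkenylmagnesium bromide 4 (not isolated)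
Conditions: MeMgBr (2.5 equiv), CuI (0.2 equiv), THF, −10 → 23 °C; then (CH2O)n, 23 → 40 °C; aq. NH4Cl
Reagents that add atoms: methylmagnesium bromide, C[Mg]Br; formaldehyde (from paraformaldehyde), C=O
Why: Copper-catalysed anti-carbomagnesiation of the propargylic alkoxide puts methyl on the internal alkyne carbon and magnesium on the terminus cis to the alkoxide (five-membered chelate 4), and hydroxymethylation with retention should give only the Z alkene (CH2OH cis to the carbinol carbon, methyl cis to the vinylic H).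

**Step 3**
Reactants: 5 (2Z,4RS)-3,7-dimethylocta-2,6-diene-1,4-diol
Product: 6 (2Z,4RS)-1,4-bis(tert-butyldimethylsilyloxy)-3,7-dimethylocta-2,6-diene
Conditions: TBSCl (2.5 equiv), imidazole, DMF, 23 °C
Reagents that add atoms: tert-butyldimethylsilyl chloride, CC(C)(C)[Si](C)(C)Cl
Why: Imidazole-assisted silylation protects both alcohols, so that no free (Z)-4-hydroxy allylic electrophile, which would close to a 2,5-dihydrofuran, ever has to be made.

**Step 4**
Reactants: 6 (2Z,4RS)-1,4-bis(tert-butyldimethylsilyloxy)-3,7-dimethylocta-2,6-diene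
Product: 7 (2Z,4RS)-1-bromo-4-(tert-butyldimethylsilyloxy)-3,7-dimethylocta-2,6-diene
Conditions: Ph3PBr2 (1.1 equiv), CH2Cl2, 0 °C
Reagents that add atoms: triphenylphosphine dibromide, BrP(Br)(c1ccccc1)(c1ccccc1)c1ccccc1
Why: Bromotriphenylphosphonium bromide converts silyl ethers directly into bromides (Appel-type SN2 through an alkoxyphosphonium ion); the unhindered primary allylic ether should react well ahead of the hindered secondary one, and substitution at the CH2 carbon keeps the Z geometry.

**Step 5**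
Reactants: 8 methyl (4S)-2,2-dimethyl-1,3-dioxolane-4-carboxylate
Product: 10 (4R)-4-ethynyl-2,2-dimethyl-1,3-dioxolane, via (S)-glyceraldehyde acetonide 9 (not isolated)
Conditions: i-Bu2AlH (1.1 equiv), CH2Cl2, −78 °C; then MeOH, K2CO3, dimethyl (1-diazo-2-oxopropyl)phosphonate, −78 → 23 °C
Reagents that add atoms: dimethyl (1-diazo-2-oxopropyl)phosphonate, CC(=O)C(=[N+]=[N-])P(=O)(OC)OC
Why: Half-reduction of the ester and Ohira–Bestmann (Seyferth–Gilbert) homologation of the aldehyde in the same flask give the terminal alkyne without disturbing the acetal-protected stereocentre (the descriptor changes only through priorities).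

**Step 6**
Reactants: 10 (4R)-4-ethynyl-2,2-dimethyl-1,3-dioxolane
Product: 11 (2R)-but-3-yne-1,2-diol
Conditions: Dowex 50WX8 (H+ form), MeOH/H2O, 23 °C
Reagents that add atoms: none
Why: Acid-catalysed acetal hydrolysis frees the diol, whose secondary alkoxide is needed to direct the next carbometalation.

**Step 7**
Reactants: 11 (2R)-but-3-yne-1,2-diol; 7 (2Z,4RS)-1-bromo-4-(tert-butyldimethylsilyloxy)-3,7-dimethylocta-2,6-diene
Product: 13 (2R,3Z,6Z,8RS)-8-(tert-butyldimethylsilyloxy)-3,7,11-trimethyldodeca-3,6,10-triene-1,2-diol, via alkenylmagnesium bromide 12 (not isolated)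
Conditions: 11 (1.4 equiv), MeMgBr (4.4 equiv), CuI (0.3 equiv), THF, −20 → 23 °C; then 7 (1.0 equiv), −20 → 0 °C; aq. NH4Cl
Reagents that add atoms: methylmagnesium bromide, C[Mg]Br
Why: The same alkoxide-directed copper-catalysed anti-carbomagnesiation gives 12 with magnesium cis to the carbinol carbon, and copper-catalysed SN2 allylation at the primary carbon of 7 (its γ-carbon is fully substituted) should give the skipped diene with both alkenes Z, the (2R) centre coming unchanged from 11.

**Step 8**
Reactants: 13 (2R,3Z,6Z,8RS)-8-(tert-butyldimethylsilyloxy)-3,7,11-trimethyldodeca-3,6,10-triene-1,2-diol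
Product: 14 (2R,3Z,6Z,8RS)-8-(tert-butyldimethylsilyloxy)-3,7,11-trimethyl-1-(triethylsilyloxy)dodeca-3,6,10-trien-2-ol
Conditions: TESCl (1.05 equiv), imidazole, CH2Cl2, −40 °C
Reagents that add atoms: chlorotriethylsilane, CC[Si](Cl)(CC)CC
Why: Sterically controlled silylation of the primary hydroxyl leaves the secondary allylic hydroxyl as the only directing group for the epoxidation.

**Step 9**
Reactants: 14 (2R,3Z,6Z,8RS)-8-(tert-butyldimethylsilyloxy)-3,7,11-trimethyl-1-(triethylsilyloxy)dodeca-3,6,10-trien-2-ol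
Product: 15 (1S)-1-[(2R,3S)-3-[(2Z,4RS)-4-(tert-butyldimethylsilyloxy)-3,7-dimethylocta-2,6-dien-1-yl]-2-methyloxiran-2-yl]-2-(triethylsilyloxy)ethan-1-ol
Conditions: Ti(OiPr)4 (0.3 equiv), t-BuOOH (decane), 4 Å MS, CH2Cl2, −20 °C
Reagents that add atoms: tert-butyl hydroperoxide, CC(C)(C)OO
Why: Titanium-alkoxide-directed epoxidation (Sharpless-type, without tartrate) touches only the allylic-alcohol alkene and delivers oxygen syn to the hydroxyl in the rotamer that keeps the carbinol H in the alkene plane facing the cis CH2 group (A(1,3) strain, threo selectivity), which sets both oxirane centres as needed for C1 and C6; the minor erythro isomer is to be removed by chromatography.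

**Step 10**
Reactants: 15 (1S)-1-[(2R,3S)-3-[(2Z,4RS)-4-(tert-butyldimethylsilyloxy)-3,7-dimethylocta-2,6-dien-1-yl]-2-methyloxiran-2-yl]-2-(triethylsilyloxy)ethan-1-ol
Product: 16 2-[(2S,3S)-3-[(2Z,4RS)-4-(tert-butyldimethylsilyloxy)-3,7-dimethylocta-2,6-dien-1-yl]-2-methyloxiran-2-yl]-2-oxoacetaldehyde
Conditions: (COCl)2, DMSO (excess), CH2Cl2, −78 → −40 °C; Et3N, −78 → 0 °C; non-aqueous work-up, used at once
Reagents that add atoms: none
Why: Swern oxidation converts the secondary alcohol into the ketone and, with excess chlorodimethylsulfonium chloride, cleaves and oxidises the primary triethylsilyl ether to the aldehyde in the same operation (a known chemoselective reaction of primary TES ethers, the secondary TBS ether being inert), giving the non-enolisable α-keto aldehyde.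

**Step 11**
Reactants: 16 2-[(2S,3S)-3-[(2Z,4RS)-4-(tert-butyldimethylsilyloxy)-3,7-dimethylocta-2,6-dien-1-yl]-2-methyloxiran-2-yl]-2-oxoacetaldehyde
Product: 17 (1S,3S,4S,6S)-4-[(3RS)-3-(tert-butyldimethylsilyloxy)-6-methylhepta-1,5-dien-2-yl]-3-hydroxy-1-methyl-7-oxabicyclo[4.1.0]heptan-2-one
Conditions: [Cu((S,S)-t-Bu-box)](SbF6)2 (10 mol %; box = 2,2′-(propane-2,2-diyl)bis(4-tert-butyl-4,5-dihydro-1,3-oxazole)), CH2Cl2, 0 °C
Reagents that add atoms: none
Why: The dicationic divalent copper centre chelates the two adjacent carbonyl oxygens (s-cis 1,2-dicarbonyl), and the (Z)-trisubstituted alkene adds through its CH terminus to the aldehyde carbon while the aldehyde oxygen takes a hydrogen from the vinylic methyl group in a concerted six-centre carbonyl-ene transition state; the closest known reactions are the Lewis-acid-catalysed cyclisation of citronellal to isopulegol and the bis(oxazoline)copper-catalysed glyoxylate-ene reaction. The carbocycle closes in a 6-exo-trig mode onto the aldehyde (the alkene's second carbon, C2′, also stays outside the ring) through a chair-like transition state flattened to a half-chair by the fused oxirane. C3 is set by the aldehyde face attacked: the (S,S) ligand exposes the si face, as in glyoxylate-ene reactions that give (S)-carbinols, and the substrate should agree, because the half-chair with C3 on the oxirane-oxygen side tilts the C2 carbonyl away from the oxirane oxygen and avoids a syn contact between the axial C3–H and the C1 methyl. C4 follows from the arrangement with both the coordinated C=O and the alkene pseudo-equatorial, which gives the 3,4-trans product and places the side chain cis to the oxirane oxygen. The step needs the aldehyde to react ahead of the ketone (more electrophilic, and only it closes a six-membered ring), hydrogen transfer from the methyl group and not from the silyloxy-bearing carbon (in the Z alkene only the methyl lies syn to the aldehyde oxygen in the trans-selective transition state), and reaction of the near alkene ahead of the prenyl alkene (six- against ten-membered ring).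

**Step 12**
Reactants: 17 (1S,3S,4S,6S)-4-[(3RS)-3-(tert-butyldimethylsilyloxy)-6-methylhepta-1,5-dien-2-yl]-3-hydroxy-1-methyl-7-oxabicyclo[4.1.0]heptan-2-one
Product: 18 (1S,3S,4S,6S)-4-[(3RS)-3-(tert-butyldimethylsilyloxy)-6-methylhepta-1,5-dien-2-yl]-1-methyl-2-oxo-7-oxabicyclo[4.1.0]heptan-3-yl 3-methylbutanoate
Conditions: (i-BuCO)2O, DMAP (cat.), pyridine, CH2Cl2, 0 → 23 °C
Reagents that add atoms: 3-methylbutanoic anhydride, CC(C)CC(=O)OC(=O)CC(C)C
Why: DMAP-catalysed acyl transfer esterifies the only free hydroxyl, and C3 should stay secure because the trans-diequatorial arrangement is also the thermodynamic one.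

**Step 13**
Reactants: 18 (1S,3S,4S,6S)-4-[(3RS)-3-(tert-butyldimethylsilyloxy)-6-methylhepta-1,5-dien-2-yl]-1-methyl-2-oxo-7-oxabicyclo[4.1.0]heptan-3-yl 3-methylbutanoate
Product: 19 (1S,3S,4S,6S)-4-[(3RS)-3-hydroxy-6-methylhepta-1,5-dien-2-yl]-1-methyl-2-oxo-7-oxabicyclo[4.1.0]heptan-3-yl 3-methylbutanoate
Conditions: HF·pyridine, pyridine, THF, 0 → 23 °C
Reagents that add atoms: none
Why: Buffered fluoride desilylation removes the allylic TBS ether without affecting the ester or the α,β-epoxy ketone.

**Step 14**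
Reactants: 19 (1S,3S,4S,6S)-4-[(3RS)-3-hydroxy-6-methylhepta-1,5-dien-2-yl]-1-methyl-2-oxo-7-oxabicyclo[4.1.0]heptan-3-yl 3-methylbutanoate
Product: 20 (1S,3S,4S,6S)-1-methyl-4-(6-methyl-3-oxohepta-1,5-dien-2-yl)-2-oxo-7-oxabicyclo[4.1.0]heptan-3-yl 3-methylbutanoate
Conditions: Dess–Martin periodinane, NaHCO3, CH2Cl2, 0 °C
Reagents that add atoms: none
Why: Buffered Dess–Martin oxidation gives the cross-conjugated enone and erases the epimeric carbinol centre, so both series converge on one compound, without moving the β,γ-alkene into conjugation.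

**Step 15**
Reactants: 20 (1S,3S,4S,6S)-1-methyl-4-(6-methyl-3-oxohepta-1,5-dien-2-yl)-2-oxo-7-oxabicyclo[4.1.0]heptan-3-yl 3-methylbutanoate
Product: 21 (1S,3S,4S,6S)-4-[(4E)-6-hydroperoxy-6-methyl-3-oxohepta-1,4-dien-2-yl]-1-methyl-2-oxo-7-oxabicyclo[4.1.0]heptan-3-yl 3-methylbutanoate
Conditions: O2, 5,10,15,20-tetraphenylporphyrin (cat.), visible light, CH2Cl2, −20 °C
Reagents that add atoms: oxygen (as singlet oxygen), O=O
Why: Schenck ene reaction: singlet oxygen should add only to the electron-rich trisubstituted alkene (both enone alkenes are inert) and abstract hydrogen preferentially from the C4′ methylene next to the ketone, so that the new (E)-alkene ends conjugated to the carbonyl and the hydroperoxide sits on the tertiary carbon.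

**Compound list**

1 | 4-methylpent-3-en-1-ol | CC(C)=CCCO | starting material
2 | 4-methylpent-3-enal | CC(C)=CCC=O | intermediate
3 | (3RS)-6-methylhept-5-en-1-yn-3-ol | C#CC(O)CC=C(C)C | intermediate
4 | (Z)-alkenylmagnesium bromide alkoxide from 3 | CC(C)=CCC(O[Mg]Br)/C(C)=C\[Mg]Br | intermediate
5 | (2Z,4RS)-3,7-dimethylocta-2,6-diene-1,4-diol | CC(C)=CCC(O)/C(C)=C\CO | intermediate
6 | (2Z,4RS)-1,4-bis(tert-butyldimethylsilyloxy)-3,7-dimethylocta-2,6-diene | CC(C)=CCC(O[Si](C)(C)C(C)(C)C)/C(C)=C\CO[Si](C)(C)C(C)(C)C | intermediate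
7 | (2Z,4RS)-1-bromo-4-(tert-butyldimethylsilyloxy)-3,7-dimethylocta-2,6-diene | CC(C)=CCC(O[Si](C)(C)C(C)(C)C)/C(C)=C\CBr | intermediate
8 | methyl (4S)-2,2-dimethyl-1,3-dioxolane-4-carboxylate | COC(=O)[C@@H]1COC(C)(C)O1 | starting material
9 | (4S)-2,2-dimethyl-1,3-dioxolane-4-carbaldehyde | O=C[C@@H]1COC(C)(C)O1 | intermediate
10 | (4R)-4-ethynyl-2,2-dimethyl-1,3-dioxolane | C#C[C@@H]1COC(C)(C)O1 | intermediate
11 | (2R)-but-3-yne-1,2-diol | C#C[C@@H](O)CO | intermediate
12 | (Z)-alkenylmagnesium bromide bis-alkoxide from 11 | Br[Mg]/C=C(C)\[C@@H](O[Mg]Br)CO[Mg]Br | intermediate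
13 | (2R,3Z,6Z,8RS)-8-(tert-butyldimethylsilyloxy)-3,7,11-trimethyldodeca-3,6,10-triene-1,2-diol | CC(C)=CCC(O[Si](C)(C)C(C)(C)C)/C(C)=C\C/C=C(C)\[C@@H](O)CO | intermediate
14 | (2R,3Z,6Z,8RS)-8-(tert-butyldimethylsilyloxy)-3,7,11-trimethyl-1-(triethylsilyloxy)dodeca-3,6,10-trien-2-ol | CC(C)=CCC(O[Si](C)(C)C(C)(C)C)/C(C)=C\C/C=C(C)\[C@@H](O)CO[Si](CC)(CC)CC | intermediate
15 | (1S)-1-[(2R,3S)-3-[(2Z,4RS)-4-(tert-butyldimethylsilyloxy)-3,7-dimethylocta-2,6-dien-1-yl]-2-methyloxiran-2-yl]-2-(triethylsilyloxy)ethan-1-ol | CC(C)=CCC(O[Si](C)(C)C(C)(C)C)/C(C)=C\C[C@@H]1O[C@]1(C)[C@@H](O)CO[Si](CC)(CC)CC | intermediate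
16 | 2-[(2S,3S)-3-[(2Z,4RS)-4-(tert-butyldimethylsilyloxy)-3,7-dimethylocta-2,6-dien-1-yl]-2-methyloxiran-2-yl]-2-oxoacetaldehyde | CC(C)=CCC(O[Si](C)(C)C(C)(C)C)/C(C)=C\C[C@@H]1O[C@]1(C)C(=O)C=O | intermediate
17 | (1S,3S,4S,6S)-4-[(3RS)-3-(tert-butyldimethylsilyloxy)-6-methylhepta-1,5-dien-2-yl]-3-hydroxy-1-methyl-7-oxabicyclo[4.1.0]heptan-2-one | C=C(C(O[Si](C)(C)C(C)(C)C)CC=C(C)C)[C@@H]1C[C@@H]2O[C@]2(C)C(=O)[C@H]1O | intermediate
18 | (1S,3S,4S,6S)-4-[(3RS)-3-(tert-butyldimethylsilyloxy)-6-methylhepta-1,5-dien-2-yl]-1-methyl-2-oxo-7-oxabicyclo[4.1.0]heptan-3-yl 3-methylbutanoate | C=C(C(O[Si](C)(C)C(C)(C)C)CC=C(C)C)[C@@H]1C[C@@H]2O[C@]2(C)C(=O)[C@H]1OC(=O)CC(C)C | intermediate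
19 | (1S,3S,4S,6S)-4-[(3RS)-3-hydroxy-6-methylhepta-1,5-dien-2-yl]-1-methyl-2-oxo-7-oxabicyclo[4.1.0]heptan-3-yl 3-methylbutanoate | C=C(C(O)CC=C(C)C)[C@@H]1C[C@@H]2O[C@]2(C)C(=O)[C@H]1OC(=O)CC(C)C | intermediate
20 | (1S,3S,4S,6S)-1-methyl-4-(6-methyl-3-oxohepta-1,5-dien-2-yl)-2-oxo-7-oxabicyclo[4.1.0]heptan-3-yl 3-methylbutanoate | C=C(C(=O)CC=C(C)C)[C@@H]1C[C@@H]2O[C@]2(C)C(=O)[C@H]1OC(=O)CC(C)C | intermediate
21 | (1S,3S,4S,6S)-4-[(4E)-6-hydroperoxy-6-methyl-3-oxohepta-1,4-dien-2-yl]-1-methyl-2-oxo-7-oxabicyclo[4.1.0]heptan-3-yl 3-methylbutanoate | C=C(C(=O)/C=C/C(C)(C)OO)[C@@H]1C[C@@H]2O[C@]2(C)C(=O)[C@H]1OC(=O)CC(C)C | target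

**Step count.** Total: 15 steps. Longest linear sequence: 13 steps (steps 1–4, then 7–15, from 4-methylpent-3-en-1-ol).

**Steps most likely to fail**

1. Step 11 (key step). The ring closure may occur on the wrong aldehyde face (the half-chair with C3 on the methyl side), or the cationic copper Lewis acid may open or rearrange the oxirane. The fallback sets out from 15 and returns to the route at 20; it closes the ring at the alcohol oxidation level with a simple aldehyde. Silylation of the secondary hydroxyl of 15 (TBSOTf, 2,6-lutidine) should give the tris-silyl ether F1. Swern conditions then cleave and oxidise only the primary TES ether, giving the α-silyloxy aldehyde F2. Me2AlCl (CH2Cl2, −78 °C) should effect the citronellal-type carbonyl-ene cyclisation to the cyclohexanol F3. Acylation with 3-methylbutanoic anhydride gives the ester F4, HF·pyridine removes both TBS groups to give the diol F5, and Dess–Martin periodinane oxidises both secondary alcohols to give 20.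

2. Step 15. Hydrogen may be abstracted from a methyl group instead of from C4′, which would give the secondary hydroperoxide with an isopropenyl terminus. The fallback sets out from 20 and returns at 21 without any new compound: a triplet-oxygen radical-chain autoxidation (O2, N-hydroxyphthalimide cat., MeCN, 30 °C). Hydrogen abstraction from the doubly activated C4′ methylene gives a delocalised allyl radical; oxygen trapping is reversible, so the conjugated tertiary hydroperoxide should accumulate, as in the autoxidation of β,γ-unsaturated ketones.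

3. Step 7. The carbomagnesiation of the dialkoxide may be incomplete, or residual MeMgBr may consume bromide 7 or attack it in an SN2′ sense. The fallback sets out from 11 and returns at 13. The alkenylmagnesium 12 is quenched with Bu3SnCl to give the (Z)-vinylstannane F6, which is purified and joined to 7 by a Stille coupling (Pd2(dba)3, tri(2-furyl)phosphine, CuI, DMF, 23 °C), with retention of both alkene geometries expected.

**Further compounds**

F1 | step 11 | (1S)-1-(tert-butyldimethylsilyloxy)-1-[(2S,3S)-3-[(2Z,4RS)-4-(tert-butyldimethylsilyloxy)-3,7-dimethylocta-2,6-dien-1-yl]-2-methyloxiran-2-yl]-2-(triethylsilyloxy)ethane | CC(C)=CCC(O[Si](C)(C)C(C)(C)C)/C(C)=C\C[C@@H]1O[C@]1(C)[C@@H](O[Si](C)(C)C(C)(C)C)CO[Si](CC)(CC)CC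
F2 | step 11 | (2R)-2-(tert-butyldimethylsilyloxy)-2-[(2S,3S)-3-[(2Z,4RS)-4-(tert-butyldimethylsilyloxy)-3,7-dimethylocta-2,6-dien-1-yl]-2-methyloxiran-2-yl]acetaldehyde | CC(C)=CCC(O[Si](C)(C)C(C)(C)C)/C(C)=C\C[C@@H]1O[C@]1(C)[C@@H](O[Si](C)(C)C(C)(C)C)C=O
F3 | step 11 | (1S,2S,3S,4S,6S)-2-(tert-butyldimethylsilyloxy)-4-[(3RS)-3-(tert-butyldimethylsilyloxy)-6-methylhepta-1,5-dien-2-yl]-1-methyl-7-oxabicyclo[4.1.0]heptan-3-ol | C=C(C(O[Si](C)(C)C(C)(C)C)CC=C(C)C)[C@@H]1C[C@@H]2O[C@]2(C)[C@@H](O[Si](C)(C)C(C)(C)C)[C@H]1O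
F4 | step 11 | (1S,2S,3S,4S,6S)-2-(tert-butyldimethylsilyloxy)-4-[(3RS)-3-(tert-butyldimethylsilyloxy)-6-methylhepta-1,5-dien-2-yl]-1-methyl-7-oxabicyclo[4.1.0]heptan-3-yl 3-methylbutanoate | C=C(C(O[Si](C)(C)C(C)(C)C)CC=C(C)C)[C@@H]1C[C@@H]2O[C@]2(C)[C@@H](O[Si](C)(C)C(C)(C)C)[C@H]1OC(=O)CC(C)C
F5 | step 11 | (1R,2S,3S,4S,6S)-2-hydroxy-4-[(3RS)-3-hydroxy-6-methylhepta-1,5-dien-2-yl]-1-methyl-7-oxabicyclo[4.1.0]heptan-3-yl 3-methylbutanoate | C=C(C(O)CC=C(C)C)[C@@H]1C[C@@H]2O[C@]2(C)[C@@H](O)[C@H]1OC(=O)CC(C)C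
F0 | step 15 | none | none
F6 | step 7 | (2R,3Z)-3-methyl-4-(tributylstannyl)but-3-ene-1,2-diol | CCCC[Sn](CCCC)(CCCC)/C=C(C)\[C@@H](O)CO
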